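**Plan**
- Retrosynthetic cuts, in order: C8=C17 (carbonyl methylenation), C12–C13 (B-alkyl Suzuki coupling), C3–C4 (ring A, sigmatropic ring contraction), C4=C5 and C18–O (lactone), then C1–C10 and C9–C11 (three-component coupling on a ring B enone).
- Forward: ring B is a commercial cyclohexenone ketal; vinyl conjugate addition and acrolein aldol set C9, C10 and a C1 carbinol; a δ-lactone is tied from the C1 oxygen to C5; an Ireland–Claisen ring contraction closes ring A; the side chain, the C8 enone and the methylene follow.
- Enabling feature: quaternary C4 carries an oxidised carbon (C18, the acetoxymethyl carbon) and ring A holds exactly three carbons (C3, C2, C1) between C4 and C10. C18 can therefore be a lactone carbonyl whose oxygen sits on C1, so that C3=C2–C1–O–C18=C4 is an allyl ketene acetal bridged by C5–C10.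
- Stereochemistry: C10 anti to the C9 vinyl group and C1 from a closed aldol transition state (relative); absolute configuration from a Sharpless kinetic resolution at C1; C1 relays to C4 in the [3,3] shift; C5 from face-selective protonation during enone conjugation; 13E from the enol triflate.
- Helpers removed later: the C1 oxygen (leaves as the C1=C2 alkene, hydrogenated in step 12), the C8 dioxolane, and the C5=C6 alkene (moved into conjugation in step 13).

Key step: step 7

Remark: positions follow labdane numbering (ring A = C1–C5 and C10; ring B = C5–C10; C17 = methylene carbon; C18 = acetoxymethyl carbon; C19 and C20 = methyls on C4 and C10); the target is the ent-labdane enantiomer encoded by the given SMILES.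

**Step 1**
Reactants: 1 1,4-dioxaspiro[4.5]dec-6-en-8-one; 2 iodine
Product: 3 7-iodo-1,4-dioxaspiro[4.5]dec-6-en-8-one
Conditions: I2, pyridine, CH2Cl2, 0 °C to rt
Reagents that add atoms: iodine [I][I]
Why: α-Iodination of a cyclic enone by the pyridine-mediated addition–iodination–elimination sequence should give the 2-iodoenone only, and the ketal is stable to the basic medium.

**Step 2**
Reactants: 3 7-iodo-1,4-dioxaspiro[4.5]dec-6-en-8-one; 4 methylboronic acid
Product: 5 7-methyl-1,4-dioxaspiro[4.5]dec-6-en-8-one
Conditions: Pd(OAc)2 (cat.), SPhos, K3PO4, toluene–H2O, 80 °C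
Reagents that add atoms: methylboronic acid CB(O)O
Why: Suzuki–Miyaura coupling of the α-iodoenone replaces iodine by the future C20 methyl group and leaves enone and ketal intact.

**Step 3**
Reactants: 5 7-methyl-1,4-dioxaspiro[4.5]dec-6-en-8-one; 6 vinylmagnesium bromide; 7 acrolein
Product: 9 racemic (6S*,7R*)-7-[(1R*)-1-hydroxyprop-2-en-1-yl]-7-methyl-6-vinyl-1,4-dioxaspiro[4.5]decan-8-one, via bromomagnesium enolate 8 (not isolated)
Conditions: vinylMgBr, CuBr·SMe2 (cat.), THF, −40 °C; then acrolein, −78 °C; aq. NH4Cl
Reagents that add atoms: vinylmagnesium bromide C=C[Mg]Br; acrolein C=CC=O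
Why: Copper-catalysed conjugate addition gives the enolate regiospecifically, and its 1,2-aldol addition to acrolein should occur anti to the new C9 vinyl group (sets C10) and through a closed Zimmerman–Traxler chair with the aldehyde vinyl equatorial (sets C1, hydroxyl syn to the C10 methyl), giving the racemate of the needed relative configuration.

**Step 4**
Reactants: 9 racemic aldol
Product: 10 (6S,7R)-7-[(1R)-1-hydroxyprop-2-en-1-yl]-7-methyl-6-vinyl-1,4-dioxaspiro[4.5]decan-8-one
Conditions: Ti(OiPr)4, D-(−)-diisopropyl tartrate, t-BuOOH (0.6 equiv), 4 Å sieves, CH2Cl2, −20 °C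
Reagents that add atoms: none
Why: In this Sharpless kinetic resolution the unwanted enantiomer of the secondary allylic alcohol should be epoxidised fast under the D-(−)-tartrate catalyst, so that 10 is recovered and the absolute configuration of C1, C9 and C10 is fixed together (at most half of the racemate can be used).

**Step 5**
Reactants: 10 resolved allylic alcohol; 11 2-(diethoxyphosphoryl)propanoic acid
Product: 12 2-(diethoxyphosphoryl)propanoate ester of 10 (epimer mixture at the phosphonate carbon)
Conditions: N,N'-dicyclohexylcarbodiimide, DMAP (cat.), CH2Cl2, 0 °C to rt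
Reagents that add atoms: 2-(diethoxyphosphoryl)propanoic acid CCOP(=O)(OCC)C(C)C(=O)O
Why: Steglich esterification attaches C18, C4 and C19 to the C1 oxygen; the stereocentre at the phosphonate carbon is destroyed in the next step.

**Step 6**
Reactants: 12 phosphonate ester
Product: 13 unsaturated δ-lactone (C18 lactone carbonyl on the C1 oxygen, C4=C5 double bond, C1 vinyl and C9 vinyl both cis to the C10 methyl, C8 dioxolane)
Conditions: NaH, THF, 0 to 60 °C
Reagents that add atoms: none
Why: Intramolecular Horner–Wadsworth–Emmons olefination of the C5 ketone closes the six-membered lactone and forms C4=C5 without touching a stereocentre.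

**Step 7**
Reactants: 13 unsaturated δ-lactone; 14 chlorotrimethylsilane
Product: 17 bicyclic acid (ring A closed; C1=C2 and C5=C6 alkenes; C4 carries CO2H trans and methyl cis to the C10 methyl; C8 dioxolane; C9 vinyl), via silyl vinylketene acetal 15 (not isolated), via trimethylsilyl ester 16 (not isolated)
Conditions: LiN(iPr)2, Me3SiCl–Et3N, THF–DMPU, −78 °C to rt; toluene, 100 °C; then aq. citric acid
Reagents that add atoms: none
Why: Kinetic γ-deprotonation at C6 and O-silylation give the cyclic vinylketene acetal 15, in which C3=C2–C1–O–C18=C4 is an allyl ketene acetal held in a ring by the C5–C10 link; the Ireland–Claisen [3,3] shift then forms C3–C4 and breaks C1–O, contracting the oxabicycle to the carbocycle. The closest known reaction type is the Claisen rearrangement of silyl ketene acetals of vinyl-substituted δ-lactones (and of allyl esters through their dienolates) to cyclohex-3-enecarboxylic acids. Ring A (C4, C5, C10, C1, C2, C3) is closed suprafacially through a boat-like bicyclic transition state, and the allyl unit is taken into the ring so that the alkene ends up endocyclic at C1=C2. The only new stereocentre, quaternary C4, is controlled by C1: C3 can reach C4 only on the lactone face that carries the C1 vinyl group, which is the face of the C10 methyl, so C18 ends up trans and the C4 methyl cis to the C10 methyl. The step needs O- rather than C-silylation and bond formation at C4 rather than C6; only C4 completes the six-atom array, and the trigonal C5 keeps the two-atom tether free of ring-fusion strain. The C1 oxygen, the helper, leaves ring A as the C1=C2 double bond.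

**Step 8**
Reactants: 17 bicyclic acid
Product: 18 primary alcohol (C18 hydroxymethyl)
Conditions: LiAlH4, THF, 0 °C to reflux
Reagents that add atoms: none
Why: LiAlH4 reduces the hindered carboxylic acid to the neopentyl alcohol while alkenes and ketal are inert.

**Step 9**
Reactants: 18 primary alcohol; 19 acetic anhydride
Product: 20 acetate (C18 acetoxymethyl)
Conditions: Ac2O, pyridine, DMAP (cat.), CH2Cl2, rt
Reagents that add atoms: acetic anhydride CC(=O)OC(C)=O
Why: DMAP-catalysed acylation of the primary alcohol installs the acetate of the target.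

**Step 10**
Reactants: 21 methyl acetoacetate; 22 trifluoromethanesulfonic anhydride
Product: 23 methyl (2E)-3-(trifluoromethylsulfonyloxy)but-2-enoate
Conditions: Tf2O, aq. Me4NOH, hexane, 5 °C
Reagents that add atoms: trifluoromethanesulfonic anhydride O=S(=O)(OS(=O)(=O)C(F)(F)F)C(F)(F)F
Why: O-Triflation of the β-keto ester enolate in the absence of a chelating metal ion should give the (E)-enol triflate, with the triflate trans to the ester.

**Step 11**
Reactants: 20 acetate; 24 9-borabicyclo[3.3.1]nonane; 23 (E)-enol triflate
Product: 26 coupled ester (complete (13E)-side chain on C9; C1=C2, C5=C6, C8 dioxolane), via B-alkyl borane 25 (not isolated)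
Conditions: 9-BBN-H, THF, 0 °C to rt; then 23, PdCl2(dppf) (cat.), aq. K3PO4, DMF, rt
Reagents that add atoms: methyl (2E)-3-(trifluoromethylsulfonyloxy)but-2-enoate C/C(OS(=O)(=O)C(F)(F)F)=C\C(=O)OC
Why: 9-BBN should hydroborate only the terminal C11=C12 vinyl group (the ring alkenes are di- and trisubstituted), and the B-alkyl Suzuki–Miyaura coupling forms C12–C13 with retention of the triflate geometry, which fixes 13E.

**Step 12**
Reactants: 26 coupled ester
Product: 27 1,2-dihydro compound (ring A saturated; C5=C6 and side-chain enoate kept)
Conditions: H2 (1 atm), RhCl(PPh3)3 (cat.), benzene–EtOH, rt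
Reagents that add atoms: none
Why: Homogeneous hydrogenation discriminates by substitution, so the cis-disubstituted C1=C2 bond should be reduced while the trisubstituted C5=C6 alkene (between two quaternary carbons) and the trisubstituted enoate remain.

**Step 13**
Reactants: 27 1,2-dihydro compound; 28 water
Product: 29 trans-fused enone (C8 ketone, C6=C7, C5–H trans to the C10 methyl)
Conditions: HCl (2 M aq.), THF, rt
Reagents that add atoms: water O
Why: Ketal hydrolysis frees the C8 ketone and the β,γ-unsaturated ketone moves into conjugation through its dienol; protonation at C5 should come from the face opposite the axial C4 and C10 methyl groups, giving the trans ring fusion (also the expected thermodynamic one), while epimerisable C9 keeps its equatorial side chain.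

**Step 14**
Reactants: 29 trans-fused enone; 30 dibromomethane
Product: 31 methyl (13E)-18-acetoxy-ent-labda-6,8(17),13-trien-15-oate (target, 4S,5S,9R,10S)
Conditions: Zn, CH2Br2, TiCl4, THF–CH2Cl2, 0 °C to rt
Reagents that add atoms: dibromomethane BrCBr
Why: Takai–Lombardo methylenation converts the hindered, enolisable enone carbonyl into the exocyclic methylene without base, so C9 is not epimerised and the acetate and enoate esters are untouched.

**Compound list**
1 | 1,4-dioxaspiro[4.5]dec-6-en-8-one | O=C1C=CC2(CC1)OCCO2 | starting material
2 | iodine | [I][I] | starting material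
3 | 7-iodo-1,4-dioxaspiro[4.5]dec-6-en-8-one | O=C1CCC2(OCCO2)C=C1I | intermediate
4 | methylboronic acid | CB(O)O | starting material
5 | 7-methyl-1,4-dioxaspiro[4.5]dec-6-en-8-one | CC1=CC2(CCC1=O)OCCO2 | intermediate
6 | vinylmagnesium bromide | C=C[Mg]Br | starting material
7 | acrolein | C=CC=O | starting material
8 | bromomagnesium enolate of 7-methyl-6-vinyl-1,4-dioxaspiro[4.5]decan-8-one (racemic; one enantiomer drawn) | C=C[C@H]1C(C)=C(O[Mg]Br)CCC12OCCO2 | intermediate
9 | racemic (6S*,7R*)-7-[(1R*)-1-hydroxyprop-2-en-1-yl]-7-methyl-6-vinyl-1,4-dioxaspiro[4.5]decan-8-one (racemate; the enantiomer carried on is drawn) | C=C[C@@H](O)[C@]1(C)C(=O)CCC2(OCCO2)[C@H]1C=C | intermediate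
10 | (6S,7R)-7-[(1R)-1-hydroxyprop-2-en-1-yl]-7-methyl-6-vinyl-1,4-dioxaspiro[4.5]decan-8-one | C=C[C@@H](O)[C@]1(C)C(=O)CCC2(OCCO2)[C@H]1C=C | intermediate
11 | 2-(diethoxyphosphoryl)propanoic acid | CCOP(=O)(OCC)C(C)C(=O)O | starting material
12 | 2-(diethoxyphosphoryl)propanoate ester of 10 | C=C[C@@H](OC(=O)C(C)P(=O)(OCC)OCC)[C@]1(C)C(=O)CCC2(OCCO2)[C@H]1C=C | intermediate
13 | unsaturated δ-lactone (C18 carbonyl–O–C1; C4=C5; C1 and C9 vinyl groups cis to the C10 methyl; C8 dioxolane) | C=C[C@H]1OC(=O)C(C)=C2CCC3(OCCO3)[C@@H](C=C)[C@]12C | intermediate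
14 | chlorotrimethylsilane | C[Si](C)(C)Cl | starting material
15 | trimethylsilyl vinylketene acetal of 13 (C4=C18(OSiMe3)–O–C1; C5=C6) | C=C[C@H]1OC(O[Si](C)(C)C)=C(C)C2=CCC3(OCCO3)[C@@H](C=C)[C@]12C | intermediate
16 | trimethylsilyl ester of acid 17 | O1CCOC12CC=C3[C@@](C)(C(=O)O[Si](C)(C)C)CC=C[C@@]3(C)[C@@H]2C=C | intermediate
17 | bicyclic acid (C1=C2, C5=C6; C4: CO2H trans and methyl cis to the C10 methyl; C8 dioxolane; C9 vinyl cis to the C10 methyl) | O1CCOC12CC=C3[C@@](C)(C(=O)O)CC=C[C@@]3(C)[C@@H]2C=C | intermediate
18 | primary alcohol from 17 (C18 hydroxymethyl) | O1CCOC12CC=C3[C@@](C)(CO)CC=C[C@@]3(C)[C@@H]2C=C | intermediate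
19 | acetic anhydride | CC(=O)OC(C)=O | starting material
20 | acetate of 18 | O1CCOC12CC=C3[C@@](C)(COC(C)=O)CC=C[C@@]3(C)[C@@H]2C=C | intermediate
21 | methyl acetoacetate | CC(=O)CC(=O)OC | starting material
22 | trifluoromethanesulfonic anhydride | O=S(=O)(OS(=O)(=O)C(F)(F)F)C(F)(F)F | starting material
23 | methyl (2E)-3-(trifluoromethylsulfonyloxy)but-2-enoate | C/C(OS(=O)(=O)C(F)(F)F)=C\C(=O)OC | intermediate
24 | 9-borabicyclo[3.3.1]nonane | B1C2CCCC1CCC2 | starting material
25 | B-alkyl-9-BBN borane from 20 (boron on C12) | O1CCOC12CC=C3[C@@](C)(COC(C)=O)CC=C[C@@]3(C)[C@@H]2CCB2C3CCCC2CCC3 | intermediate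
26 | coupled ester (13E side chain; C1=C2, C5=C6; C8 dioxolane) | O1CCOC12CC=C3[C@@](C)(COC(C)=O)CC=C[C@@]3(C)[C@@H]2CC/C(C)=C/C(=O)OC | intermediate
27 | 1,2-dihydro compound (C5=C6; C8 dioxolane) | O1CCOC12CC=C3[C@@](C)(COC(C)=O)CCC[C@@]3(C)[C@@H]2CC/C(C)=C/C(=O)OC | intermediate
28 | water | O | starting material
29 | trans-fused enone (8-oxo, C6=C7) | O=C1C=C[C@@H]2[C@@](C)(COC(C)=O)CCC[C@@]2(C)[C@@H]1CC/C(C)=C/C(=O)OC | intermediate
30 | dibromomethane | BrCBr | starting material
31 | methyl (13E)-18-acetoxy-ent-labda-6,8(17),13-trien-15-oate (CNP0148290.1) | C=C1C=C[C@@H]2[C@@](C)(COC(C)=O)CCC[C@@]2(C)[C@@H]1CC/C(C)=C/C(=O)OC | target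

**Step count**
Total: 14 steps. Longest linear sequence: 13 steps (steps 1–9 and 11–14; step 10 is a one-step branch).

**Steps most likely to fail**

Step 7. Enolisation may go astray: the amide base may attack the lactone carbonyl, or silylation may occur on carbon, and a slow [3,3] shift would leave time for O-to-C silyl migration. The fallback closes the same C3–C4 bond ionically; it sets out from 13 and comes back at 18. Aminolysis of 13 (pyrrolidine, AlMe3) should give the hydroxy amide F1. Methyl chloroformate and pyridine convert its C1 hydroxyl into the allylic carbonate F2. LiN(SiMe3)2 then forms the amide dienolate, and Pd(PPh3)4 ionises the carbonate; the dienolate should attack the far terminus C3 of the π-allyl unit (attack at C1 would give a cyclobutane) to give the bicyclic amide F3. LiBHEt3 reduces F3 to 18. In this variant the C4 configuration rests on the dienolate conformation and not on chirality transfer, so it would have to be checked.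

Step 3. Conjugate addition at the neopentyl β-carbon next to the ketal may be slow, and leakage through open aldol transition states would erode facial selectivity at the carbinol carbon. The fallback sets out from 9 (as a C1 epimer mixture) and comes back at 10, replacing substrate control and the resolution of step 4 by a reagent-controlled reduction. Dess–Martin oxidation gives the racemic vinyl ketone F4. Reduction with the (S)-configured methyl oxazaborolidine and catecholborane at −78 °C (quaternary C10 taken as the large group) should give 10 together with the diastereomeric carbinol F5 from the other enantiomer, removed by chromatography.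

Step 6. Intramolecular olefination at the ketone flanked by the quaternary C10 may be sluggish, so that the phosphonate anion decomposes instead. The fallback sets out from 10 and comes back at 13 by aldol closure and dehydration. Propionyl chloride, pyridine and DMAP give the propionate F6. LiN(SiMe3)2 in THF at −78 °C effects intramolecular aldol addition to the C5 ketone to give the β-hydroxy δ-lactone F7 (epimer mixture at C4 and C5, both centres being destroyed next). Dehydration (SOCl2, pyridine) gives 13; any β,γ-unsaturated isomer leads to the same silyl ketene acetal in step 7.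

**Further compounds**
F1 | step 7 | hydroxy pyrrolidine amide from ring-opening of 13 | C/C(C(=O)N1CCCC1)=C2\CCC3(OCCO3)[C@@H](C=C)[C@]2(C)[C@H](O)C=C
F2 | step 7 | methyl carbonate of F1 | C/C(C(=O)N1CCCC1)=C2\CCC3(OCCO3)[C@@H](C=C)[C@]2(C)[C@H](OC(=O)OC)C=C
F3 | step 7 | bicyclic pyrrolidine amide (amide analogue of 17) | O1CCOC12CC=C3[C@@](C)(C(=O)N4CCCC4)CC=C[C@@]3(C)[C@@H]2C=C
F4 | step 3 | racemic vinyl ketone from oxidation of 9 (enantiomer leading to 10 drawn) | C=CC(=O)[C@]1(C)C(=O)CCC2(OCCO2)[C@H]1C=C
F5 | step 3 | diastereomeric carbinol from the other enantiomer of F4 | C=C[C@@H](O)[C@@]1(C)C(=O)CCC2(OCCO2)[C@@H]1C=C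
F6 | step 6 | propionate ester of 10 | C=C[C@@H](OC(=O)CC)[C@]1(C)C(=O)CCC2(OCCO2)[C@H]1C=C
F7 | step 6 | β-hydroxy δ-lactone (C5 tertiary alcohol; epimer mixture at C4 and C5) | C=C[C@H]1OC(=O)C(C)C2(O)CCC3(OCCO3)[C@@H](C=C)[C@]12C
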